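**Assumption:** both bicyclic halves of the target carry the same absolute configuration (6S,7S in the target's numbering, trans-fused 6/7 ring system). This holds because the SMILES reads as C2-related. The alcohol half has 3′R. The C10 epimers in 11 are irrelevant because C10 becomes sp2 in 13.

## Retrosynthetic overview
1. The target (18) comes from statistical mono-oxidation of the C2-symmetric diol 17. The diol comes from double Stille coupling of vinyl triflate 13 with bis-stannylethene, then hydrogenation, which builds the CH2CH2 bridge.
2. Triflate 13 comes from ketone 7. The oxepane ring is closed by 7-endo opening of epoxide 6, and the C3 carbinol is set by Shi epoxidation.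
3. Hydroxyketone 5 carries the C6 quaternary centre and the C7–OH. It comes from desymmetrizing ketoreduction of the prochiral dione 4, which comes from alkylation of dione 2, which comes from hydrogenation (dearomatization) of 2-methylresorcinol (1).
4. Ring-formation order: cyclohexane (arene hydrogenation), then oxepane, then ring alkene (enol triflate), then dimerization through the ethano bridge.

## Route

**Step 1**
Reactants: 1 (2-methylresorcinol)
Product: 2 (2-methylcyclohexane-1,3-dione)
Conditions: H2 (50 atm), Raney Ni, aq. NaOH, 50 °C; then HCl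
Reagents that add atoms: none (H2 adds only hydrogen)
Why: Catalytic hydrogenation of the resorcinol dianion dearomatizes the ring through the dihydro tautomer to the symmetric 1,3-dione; no stereocentre forms.

**Step 2**
Reactants: 2 (2-methylcyclohexane-1,3-dione) + 3 (5-bromo-2-methylpent-2-ene)
Product: 4 (2-methyl-2-(4-methylpent-3-en-1-yl)cyclohexane-1,3-dione)
Conditions: NaOH (1 equiv), NaI (cat.), H2O, 90 °C
Reagents that add atoms: none (the homoprenyl bromide 3 is a listed reactant)
Why: C-alkylation of the dione enolate in water, where hydrogen bonding suppresses O-alkylation, forms the quaternary carbon. The product is prochiral, with two enantiotopic C=O groups.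

**Step 3**
Reactants: 4
Product: 5 ((2R,3S)-3-hydroxy-2-methyl-2-(4-methylpent-3-en-1-yl)cyclohexan-1-one; OH cis to Me, trans to the chain)
Conditions: KRED (NADPH-dependent, panel-selected), NADP+ (cat.), iPrOH (10% v/v), KPi pH 7, 30 °C, stopped at mono-reduction
Reagents that add atoms: none
Why: Proposed new method: this is the symmetry-breaking key step. An NADPH-dependent ketoreductase reduces one of the two enantiotopic carbonyls, which sets C6 (quaternary) and C7 (carbinol) together in one step. Mechanistic reasoning: the enzyme pocket binds the homoprenyl chain and delivers hydride to the face syn to the chain (anti to Me), which gives the trans-ring-fusion stereochemistry. The closest known reaction is yeast or ADH desymmetrization of 2-allyl-2-methylcyclohexane-1,3-dione. That system gives the diastereomer with OH cis to the larger chain, so the enzyme must be chosen for the other one.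

**Step 4**
Reactants: 5
Product: 6 ((2R,3S)-2-{2-[(2R)-3,3-dimethyloxiran-2-yl]ethyl}-3-hydroxy-2-methylcyclohexan-1-one)
Conditions: Shi ketone (0.3 equiv), Oxone, K2CO3, Bu4NHSO4, DMM/MeCN/aq. Na2B4O7–EDTA, pH 10.5, 0 °C
Reagents that add atoms: Oxone, potassium peroxymonosulfate, [K+].OOS(=O)(=O)[O-] (donates the epoxide O)
Why: Shi asymmetric epoxidation of the unhindered trisubstituted alkene through a chiral dioxirane spiro transition state sets C3 as R. The ketone enantiomer is chosen to give R, and no ring alkene is present yet to compete.

**Step 5**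
Reactants: 6
Product: 7 ((3R,5aR,9aS)-3-hydroxy-2,2,5a-trimethyloctahydro-1-benzoxepin-6-one; trans-fused)
Conditions: CSA (10 mol %), CH2Cl2, 0 °C to rt
Reagents that add atoms: none (isomerization)
Why: Proposed new method: acid-catalyzed 7-endo epoxy-alcohol cyclization. The protonated epoxide has Markovnikov cation character at the tertiary carbon, which C7–OH attacks (equatorial OH, trans to the C5 chain). C3 is not touched, so it stays R, and C6/C7 are unchanged, so the trans ring fusion is preserved. The closest known reaction is Nicolaou/Coxon endo-selective hydroxy-epoxide opening.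

**Step 6**
Reactants: 7 + 8 (TBSOTf)
Product: 9 ((3R,5aR,9aS)-3-(tert-butyldimethylsilyloxy)-2,2,5a-trimethyloctahydro-1-benzoxepin-6-one)
Conditions: TBSOTf (1.5 equiv), 2,6-lutidine, CH2Cl2, −78 to 0 °C
Reagents that add atoms: TBSOTf, CC(C)(C)[Si](C)(C)OS(=O)(=O)C(F)(F)F
Why: Silylation of the hindered secondary alcohol (flanked by CMe2) with a silyl triflate; no stereocentre is changed. The alcohol is protected for the enolate chemistry.

**Step 7**
Reactants: 9 + 10 (MeI)
Product: 11 ((3R,5aR,9aS)-3-TBSO-2,2,5a,7-tetramethyloctahydro-1-benzoxepin-6-one, C7 epimeric mixture)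
Conditions: LDA (1.1 equiv), THF, −78 °C; then MeI (1.5 equiv), −78 to 0 °C
Reagents that add atoms: MeI, CI
Why: Only C10 (benzoxepine C7) is enolizable, because C6 is quaternary, so enolate alkylation places the methyl regiospecifically. The new C10 centre is transient because it becomes sp2 in step 8.

**Step 8**
Reactants: 11 + 12 (PhNTf2)
Product: 13 (vinyl triflate, (3R,5aR,9aS)-3-TBSO-2,2,5a,7-tetramethyl-2,3,4,5,5a,8,9,9a-octahydro-1-benzoxepin-6-yl triflate)
Conditions: KHMDS (1.2 equiv), THF, −78 °C; then PhNTf2, −78 to 0 °C
Reagents that add atoms: PhNTf2, O=S(=O)(N(c1ccccc1)S(=O)(=O)C(F)(F)F)C(F)(F)F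
Why: Enolate O-triflation gives the tetrasubstituted enol triflate, which is the ring alkene C10=C11 with the substituents in place. It also protects that alkene from epoxidation earlier in the sequence. This removes the C10 stereocentre and leaves C6/C7 untouched.

**Step 9**
Reactants: 13 (2 equiv) + 14 ((E)-1,2-bis(tributylstannyl)ethene, 1 equiv)
Product: 15 (bis-TBS triene dimer)
Conditions: Pd(PPh3)4 (10 mol %), CuCl, LiCl, DMSO, 60 °C
Reagents that add atoms: 14, CCCC[Sn](CCCC)(CCCC)/C=C/[Sn](CCCC)(CCCC)CCCC (supplies the C12=C13 unit)
Why: Double Stille coupling (Liebeskind–Corey conditions) joins two hindered vinyl triflates through the ethenylene bridge with retention of alkene geometry. It needs no new stereocentre, and the C2-symmetric dimer carries the pre-set C6/C7/C3 centres.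

**Step 10**
Reactants: 15
Product: 16 (bis-TBS saturated dimer with the CH2CH2 bridge)
Conditions: H2 (1 atm), 10% Pd/C, EtOAc, rt
Reagents that add atoms: none
Why: Hydrogenation is chemoselective for the unhindered disubstituted central alkene. The two tetrasubstituted ring alkenes next to the quaternary centres are inert at 1 atm.

**Step 11**
Reactants: 16
Product: 17 (C2-symmetric diol)
Conditions: TBAF (4 equiv), THF, 50 °C
Reagents that add atoms: none (the silyl groups are removed)
Why: Fluoride-mediated Si–O cleavage, with heating needed for the hindered TBS ethers. No stereocentre is affected.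

**Step 12**
Reactants: 17
Product: 18 (target)
Conditions: Dess–Martin periodinane (0.6 equiv), NaHCO3, CH2Cl2, 0 °C; chromatographic separation, recycle diol
Reagents that add atoms: none (the oxidant removes hydrogen)
Why: Mono-oxidation of the diol is a statistical symmetry break, because the two remote, identical secondary alcohols react independently. It destroys only the C3 stereocentre of the oxidized half. The expected mono-ketone yield is about 40–45%, with the diol recovered.

## Compound list
1 | 2-methylresorcinol | Cc1c(O)cccc1O | starting material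
2 | 2-methylcyclohexane-1,3-dione | CC1C(=O)CCCC1=O | intermediate
3 | 5-bromo-2-methylpent-2-ene | CC(C)=CCCBr | starting material
4 | 2-methyl-2-(4-methylpent-3-en-1-yl)cyclohexane-1,3-dione | CC(C)=CCCC1(C)C(=O)CCCC1=O | intermediate
5 | (2R,3S)-3-hydroxy-2-methyl-2-(4-methylpent-3-en-1-yl)cyclohexan-1-one | O=C1CCC[C@H](O)[C@@]1(C)CCC=C(C)C | intermediate
6 | (2R,3S)-2-{2-[(2R)-3,3-dimethyloxiran-2-yl]ethyl}-3-hydroxy-2-methylcyclohexan-1-one | O=C1CCC[C@H](O)[C@@]1(C)CC[C@H]2OC2(C)C | intermediate
7 | (3R,5aR,9aS)-3-hydroxy-2,2,5a-trimethyloctahydro-1-benzoxepin-6-one | O=C1CCC[C@@H]2OC(C)(C)[C@H](O)CC[C@@]12C | intermediate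
8 | tert-butyldimethylsilyl triflate | CC(C)(C)[Si](C)(C)OS(=O)(=O)C(F)(F)F | starting material (reagent)
9 | TBS ether of 7 | O=C1CCC[C@@H]2OC(C)(C)[C@H](O[Si](C)(C)C(C)(C)C)CC[C@@]12C | intermediate
10 | iodomethane | CI | starting material (reagent)
11 | 7-methyl ketone (C7 epimers) | O=C1C(C)CC[C@@H]2OC(C)(C)[C@H](O[Si](C)(C)C(C)(C)C)CC[C@@]12C | intermediate
12 | N-phenylbis(trifluoromethanesulfonimide) | O=S(=O)(N(c1ccccc1)S(=O)(=O)C(F)(F)F)C(F)(F)F | starting material (reagent)
13 | vinyl triflate | FC(F)(F)S(=O)(=O)OC1=C(C)CC[C@@H]2OC(C)(C)[C@H](O[Si](C)(C)C(C)(C)C)CC[C@@]12C | intermediate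
14 | (E)-1,2-bis(tributylstannyl)ethene | CCCC[Sn](CCCC)(CCCC)/C=C/[Sn](CCCC)(CCCC)CCCC | starting material (reagent)
15 | bis-TBS triene dimer | C1(/C=C/C2=C(C)CC[C@@H]3OC(C)(C)[C@H](O[Si](C)(C)C(C)(C)C)CC[C@@]23C)=C(C)CC[C@@H]2OC(C)(C)[C@H](O[Si](C)(C)C(C)(C)C)CC[C@@]12C | intermediate
16 | bis-TBS saturated dimer | C1(CCC2=C(C)CC[C@@H]3OC(C)(C)[C@H](O[Si](C)(C)C(C)(C)C)CC[C@@]23C)=C(C)CC[C@@H]2OC(C)(C)[C@H](O[Si](C)(C)C(C)(C)C)CC[C@@]12C | intermediate
17 | C2-symmetric diol | C1(CCC2=C(C)CC[C@@H]3OC(C)(C)[C@H](O)CC[C@@]23C)=C(C)CC[C@@H]2OC(C)(C)[C@H](O)CC[C@@]12C | intermediate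
18 | target | CC1=C(CCC2=C(C)CC[C@@H]3OC(C)(C)[C@H](O)CC[C@@]23C)[C@]2(C)CCC(=O)C(C)(C)O[C@H]2CC1 | target

## Totals
Total step count: 12. Longest linear sequence: 12 (steps 1–8 run once on bulk monomer; step 9 consumes two equivalents of 13).

## Three steps most likely to fail
1. **Step 3 (ketoreductase desymmetrization).** Known enzymes and catalysts put the OH cis to the larger chain, the opposite of what the trans-fused target needs.
   - Fallback: reduce dione 2 to (3S)-3-hydroxy-2-methylcyclohexanone (yeast or Ru transfer hydrogenation) and silylate it. Then make the silyl enol ether, run a Mukaiyama–Michael addition to acrolein anti to OTBS, and do a Wittig with Me2C=PPh3 and a TBAF deprotection to reach 5.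
2. **Step 5 (7-endo cyclization).** The 6-exo tetrahydropyran from attack at C3 may dominate over the oxepane.
   - Fallback: Michael addition of a silyl enol ether to isopropyl vinyl ketone gives an isopropyl-ketone chain. Then α-bromination and Ag+-promoted intramolecular etherification (oxyallyl-cation capture) build the oxepan-3-one, and a stereoselective reduction sets the alcohol half.
3. **Step 9 (double Stille coupling of hindered tetrasubstituted triflates).** The oxidative addition or the second coupling may stall.
   - Fallback: treat ketone 11 with BrMg–C≡C–MgBr to give a bis-propargylic diol. Hydrogenate the alkyne (Pd/C, H2) and dehydrate with Burgess reagent to form the tetrasubstituted ring alkenes.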